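Follow one molecule.

the same everywhere: substrate 0.80 M (in portions, 2)

| flask | reagent | remark | time |
|---|---|---|---|
| blue | 1.5 equiv | run made earlier; portions every 2.5 d |  |
| flask | 1.00 equiv | the portions of substrate follow each other after 2.5 d, the first at the start | 5.0 d |

- blue (time / h: target / %, substrate / %, intermediate D / %): 6.00: 27.6, 9.0, 1.6; 12.0: 35.3, 3.5, 0.7; 20.0: 37.7, 0.8, 2.4; 25.0: 38.5, 2.2, 3.4; 30.0: 37.9, 1.1, 1.5; 40.0: 40.4, 1.0, 3.1

(standard deviation of a reading: 1 percentage point)

- in percentages every species weighs as the substrate in it: one side product or self-condensation product counts as two
- what may be going on: intermediate B <-> intermediate C; substrate + intermediate B -> side product; intermediate A -> intermediate B; substrate + reagent <-> intermediate A; substrate + reagent -> target; intermediate A <-> intermediate D; 2 substrate -> self-condensation product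

- the target in the flask at 5.0 d, as a percentage of the substrate charged
- the substrate in the flask at 5.0 d, as a percentage of the substrate charged
- the intermediate D in the flask at 5.0 d, as a percentage of the substrate charged

A molecule of substrate stands at a fork: it meets reagent and becomes target, or it takes one of the other paths. The blue readings stop at 40.0 h, earlier than blue's second portion, so they describe the first portion, half of the charge. Blue's last target reading is 40.4% of the whole charge. Doubling it gives 80.8%, the share of blue's first portion standing as target at that time, which I call the end chance, a selectivity. It is a reading: the target reading behind it carries a scatter of 1 percentage point.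

Two people argue over the flask, which has 1.00 equiv of reagent. The first holds that the end chance travels: both portions face the same fork, so if the forecast's substrate stays unreacted, target is 77.6%. The second made the forecast and expects a worse fork for the later portion as [reagent] falls against [substrate]; in its words, the “second portion then meets near-equimolar reagent”. The forecast gives target 68%, substrate 4% and intermediate D 4%.

The flask gives target 74.0%, substrate 4.61% and intermediate D 3.44%. The first view misses by 3.6 points, less than the forecast's 6 points.

    intermediate B ⇌ intermediate C (K = 1.10, k = 4.20 × 10⁻⁷ s⁻¹)
    substrate + intermediate B → side product (k = 6.10 × 10⁻⁶ M⁻¹ s⁻¹)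
    intermediate A → intermediate B (k = 1.80 × 10⁻⁶ s⁻¹)
    substrate + reagent ⇌ intermediate A (K = 1.70 M⁻¹, k = 1.60 × 10⁻⁵ M⁻¹ s⁻¹)
    substrate + reagent → target (k = 4.90 × 10⁻⁵ M⁻¹ s⁻¹)
    intermediate A ⇌ intermediate D (K = 1.10, k = 5.40 × 10⁻⁶ s⁻¹)
    2 substrate → self-condensation product (k = 9.00 × 10⁻⁶ M⁻¹ s⁻¹)

The flask is not at rest at 5.0 d: it still holds substrate at 4.61%, intermediate A at 2.26% and intermediate D at 3.44%. Left ten times as long, these stand at 0%, 0% and 0%, while target climbs to 82.4%. The end chance read from blue, laid on the whole charge, is 80.8%, which is 1.6 points below that target.

The neighbour with 0.600 equiv of reagent has less reagent than substrate, so reagent is the limiting reagent, and as my own rough estimate the end chance laid on the reagent charged gives 48.5%. The neighbour gives target 51.2% with substrate 14.4% left; that target is 59.8% of the substrate no longer free, below the end chance, and in this neighbour the forecast's worsening fork is the view that stands.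

The data were generated by integration on assumed constants, and the scatter is random.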